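## Retrosynthetic overview
1. The acetate, C1 (Colvin homologation), C2–C3 (cross-metathesis) and C4–C5 (chelation-controlled allylation, which sets C6) are removed to reach an oxocene-2-carbaldehyde and its ethyl ester.
2. Key disconnection, O–C7 and C7–C8: the oxocene is the three-atom ring expansion product of a 2-vinyloxolane and the carbene from ethyl diazoacetate (photolysis, oxonium ylide, [2,3] shift). This step also gives the Z C9=C10 alkene and sets C7.
3. C13–O and C12–Br come from a 5-endo bromoetherification of (3S,5E)-octa-1,5-dien-3-ol.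
4. The dienol comes from (S)-epichlorohydrin (the only bought stereocentre, C10), but-1-yne and one CH2. Chirality is relayed C10 → C12/C13 → C7 → C6, and C10 is erased in the ring expansion.
5. Ring order: the oxolane forms first (step 3) and is then enlarged to the oxocene (step 4), the only ring of the target.

Assumption: the SMILES is natural (+)-laurencin, (6R,7R,12S,13R) in laurencin numbering (C1 = alkyne CH, C15 = ethyl CH3); this numbering is used for atom labels below.

## Route

Step 1
Reactants: 1 but-1-yne; 2 (S)-epichlorohydrin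
Product: 5 (2S,4E)-1-chlorohept-4-en-2-ol, via (E)-but-1-enyl(diisobutyl)alane 3 (not isolated), via lithium (E)-but-1-enyl(butyl)diisobutylalanate 4 (not isolated)
Conditions: 1, i-Bu2AlH, hexane, 50 °C (sealed); n-BuLi, THF, −78 °C; 2, −78 → 0 °C; 1 M HCl
Reagents that add atoms: none
Why: Hydroalumination–alanate epoxide opening: syn addition of Al–H to the terminal alkyne fixes the E geometry of C12=C13, and the alkenyl group of the ate complex is transferred with retention to the unsubstituted epoxide carbon of 2 (SN2), so the bought stereocentre (future C10) is not touched and the chloride survives at or below 0 °C.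

Step 2
Reactants: 5 (2S,4E)-1-chlorohept-4-en-2-ol
Product: 7 (3S,5E)-octa-1,5-dien-3-ol, via (2S)-2-[(2E)-pent-2-enyl]oxirane 6 (not isolated)
Conditions: trimethylsulfonium iodide (4 equiv), n-BuLi (3.8 equiv), THF, −10 °C; then 5, −10 °C → rt
Reagents that add atoms: trimethylsulfonium iodide, C[S+](C)C.[I-]
Why: One-carbon epoxide-to-allylic-alcohol homologation with dimethylsulfonium methylide: the first equivalent of base closes the chlorohydrin to terminal epoxide 6 (Williamson closure at CH2Cl), the ylide opens 6 at its CH2 terminus and a further equivalent of base expels dimethyl sulfide by E2, all at carbons next to the stereocentre and not at it, so it stays S.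

Step 3
Reactants: 7 (3S,5E)-octa-1,5-dien-3-ol
Product: 8 (2R,3S,5S)-3-bromo-2-ethyl-5-vinyloxolane (Et/Br trans; Et/vinyl trans)
Conditions: NBS (1.05 equiv), MeCN, −20 → 0 °C, dark; chromatography
Reagents that add atoms: N-bromosuccinimide, O=C1CCC(=O)N1Br
Why: 5-endo-trig bromoetherification: NBS attacks the electron-richer 1,2-disubstituted alkene, anti addition across the E alkene makes Br and Et trans, and an envelope transition state with the vinyl group pseudo-equatorial places vinyl cis to Br and trans to Et, as in the 2,5-trans-selective 5-endo iodocyclisations of (E)-homoallylic alcohols, so C10 controls C12 and C13 and the minor 2,5-cis isomer is removed on silica.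

Step 4
Reactants: 8 (2R,3S,5S)-3-bromo-2-ethyl-5-vinyloxolane; 9 ethyl diazoacetate
Product: 12 ethyl (2R,4Z,7S,8R)-7-bromo-8-ethyl-3,6,7,8-tetrahydro-2H-oxocine-2-carboxylate, via ethoxycarbonylcarbene 10 (not isolated), via oxonium ylide 11 (not isolated)
Conditions: 9 (2 equiv, syringe pump, 10 h), 8 (1 M), CH2Cl2, hν (370 nm LEDs), 0 °C, no catalyst; stop at ca. 60% conversion, recover 8
Reagents that add atoms: none
Why: Proposed new method: catalyst-free, light-driven three-atom ring expansion of a 2-vinyloxolane by an acceptor-only diazoacetate, in which 370 nm photolysis of 9 expels N2 to give singlet carbene 10, whose empty p orbital is captured by the most Lewis-basic site of 8, the ring oxygen, to give free oxonium ylide 11; fast pyramidal inversion at O+ lets the ylide carbon reach the face syn to the vinyl group (anti to the C13 ethyl group, because 8 is 2,5-trans), and a concerted suprafacial [2,3]-sigmatropic shift through a five-membered envelope makes C7–C8, breaks O–C10 and moves the double bond to C9=C10, with the short C–O bonds and the strain of an E-oxocene favouring the folded transition state that gives the Z alkene; with the ester exo (pointing away from the oxolane) the new C7 centre is R, cis to the ethyl group across the ring oxygen, so C13 (through C10) controls C7 while C10 is erased; the closest known reaction types are the copper- or rhodium-carbenoid oxonium-ylide [2,3] rearrangement of allylic ethers, the light-driven one-atom ring expansion of oxetanes with aryldiazoacetates and the [2,3] ring growing of 2-vinylthiolanium ylides, none of which has been shown as a metal-free photochemical five-to-eight enlargement of a halogenated, stereodefined 2-vinyloxolane.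

Step 5
Reactants: 12 ethyl (2R,4Z,7S,8R)-7-bromo-8-ethyl-3,6,7,8-tetrahydro-2H-oxocine-2-carboxylate
Product: 13 (2R,4Z,7S,8R)-7-bromo-8-ethyl-3,6,7,8-tetrahydro-2H-oxocine-2-carbaldehyde
Conditions: i-Bu2AlH (1.1 equiv), CH2Cl2, −78 °C; aq. potassium sodium tartrate
Reagents that add atoms: none
Why: Partial ester reduction with one hydride equivalent at −78 °C, which for alpha-alkoxy esters stops cleanly at the aldehyde stage until work-up; no base is present, so C7 is not epimerised, and the secondary bromide and the alkene are inert.

Step 6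
Reactants: 13 (2R,4Z,7S,8R)-7-bromo-8-ethyl-3,6,7,8-tetrahydro-2H-oxocine-2-carbaldehyde; 14 allyltributylstannane
Product: 15 (1R)-1-[(2R,4Z,7S,8R)-7-bromo-8-ethyl-3,6,7,8-tetrahydro-2H-oxocin-2-yl]but-3-en-1-ol
Conditions: MgBr2·OEt2 (3 equiv), CH2Cl2, −78 °C; 14 (1.5 equiv), −78 → −20 °C
Reagents that add atoms: none
Why: Chelation-controlled (Cram-chelate, Keck-type) allylstannane addition: MgBr2 binds the aldehyde oxygen and the ring oxygen in a five-membered chelate and the allyl group attacks the face flanked by C7–H rather than C8H2, giving the syn (6R,7R) alcohol, so C7 controls C6.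

Step 7
Reactants: 15 (1R)-1-[(2R,4Z,7S,8R)-7-bromo-8-ethyl-3,6,7,8-tetrahydro-2H-oxocin-2-yl]but-3-en-1-ol; 16 (E)-crotonaldehyde
Product: 17 (2E,5R)-5-[(2R,4Z,7S,8R)-7-bromo-8-ethyl-3,6,7,8-tetrahydro-2H-oxocin-2-yl]-5-hydroxypent-2-enal
Conditions: 16 (5 equiv), second-generation Hoveyda–Grubbs catalyst RuCl2(H2IMes)(=CH-C6H4-2-O-i-Pr) (5 mol %), CH2Cl2, 40 °C
Reagents that add atoms: none
Why: Olefin cross-metathesis of a terminal homoallylic alkene with an electron-poor enal partner gives the E-enal under thermodynamic control and releases propene, while the internal Z alkene of the oxocene, the kind of product that ring-closing metathesis itself delivers, reacts more slowly and re-closes if opened.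

Step 8
Reactants: 17 (2E,5R)-5-[(2R,4Z,7S,8R)-7-bromo-8-ethyl-3,6,7,8-tetrahydro-2H-oxocin-2-yl]-5-hydroxypent-2-enal
Product: 18 deacetyllaurencin, (1R,3E)-1-[(2R,4Z,7S,8R)-7-bromo-8-ethyl-3,6,7,8-tetrahydro-2H-oxocin-2-yl]hex-3-en-5-yn-1-ol
Conditions: Me3SiCHN2 (2.5 equiv), LiN(i-Pr)2 (2.5 equiv), THF, −78 °C; 17; −78 → 0 °C
Reagents that add atoms: (trimethylsilyl)diazomethane, C[Si](C)(C)C=[N+]=[N-]
Why: Colvin rearrangement (Seyferth–Gilbert-type homologation): the lithiated silyldiazomethane adds 1,2 to the enal, and Peterson-type loss of lithium trimethylsilanolate followed by loss of N2 with a 1,2-hydride shift gives the terminal alkyne without touching the E alkene; the extra equivalent of reagent only deprotonates the C6 hydroxyl, and at −78 °C the secondary bromide is not eliminated.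

Step 9
Reactants: 18 deacetyllaurencin
Product: 19 (+)-laurencin, (1R,3E)-1-[(2R,4Z,7S,8R)-7-bromo-8-ethyl-3,6,7,8-tetrahydro-2H-oxocin-2-yl]hex-3-en-5-yn-1-yl acetate
Conditions: Ac2O, pyridine, DMAP (cat.), CH2Cl2, rt
Reagents that add atoms: acetic anhydride, CC(=O)OC(C)=O
Why: DMAP-catalysed O-acylation of the only hydroxyl group, with retention at C6.

## Compound list
1 | but-1-yne | CCC#C | starting material
2 | (S)-epichlorohydrin, (2S)-2-(chloromethyl)oxirane | ClC[C@@H]1CO1 | starting material
3 | (E)-but-1-enyl(diisobutyl)alane | CC/C=C/[Al](CC(C)C)CC(C)C | intermediate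
4 | lithium (E)-but-1-enyl(butyl)diisobutylalanate | [Li+].CC/C=C/[Al-](CCCC)(CC(C)C)CC(C)C | intermediate
5 | (2S,4E)-1-chlorohept-4-en-2-ol | ClC[C@@H](O)C/C=C/CC | intermediate
6 | (2S)-2-[(2E)-pent-2-enyl]oxirane | CC/C=C/C[C@H]1CO1 | intermediate
7 | (3S,5E)-octa-1,5-dien-3-ol | C=C[C@@H](O)C/C=C/CC | intermediate
8 | (2R,3S,5S)-3-bromo-2-ethyl-5-vinyloxolane | C=C[C@@H]1C[C@H](Br)[C@@H](CC)O1 | intermediate
9 | ethyl diazoacetate | CCOC(=O)C=[N+]=[N-] | starting material
10 | ethoxycarbonylcarbene | CCOC(=O)[CH] | intermediate
11 | oxonium ylide (O-ethoxycarbonylmethylide of 8) | C=C[C@@H]1C[C@H](Br)[C@@H](CC)[O+]1[CH-]C(=O)OCC | intermediate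
12 | ethyl (2R,4Z,7S,8R)-7-bromo-8-ethyl-3,6,7,8-tetrahydro-2H-oxocine-2-carboxylate | CCOC(=O)[C@H]1C/C=C\C[C@H](Br)[C@@H](CC)O1 | intermediate
13 | (2R,4Z,7S,8R)-7-bromo-8-ethyl-3,6,7,8-tetrahydro-2H-oxocine-2-carbaldehyde | O=C[C@H]1C/C=C\C[C@H](Br)[C@@H](CC)O1 | intermediate
14 | allyltributylstannane | C=CC[Sn](CCCC)(CCCC)CCCC | starting material
15 | (1R)-1-[(2R,4Z,7S,8R)-7-bromo-8-ethyl-3,6,7,8-tetrahydro-2H-oxocin-2-yl]but-3-en-1-ol | C=CC[C@@H](O)[C@H]1C/C=C\C[C@H](Br)[C@@H](CC)O1 | intermediate
16 | (E)-crotonaldehyde | C/C=C/C=O | starting material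
17 | (2E,5R)-5-[(2R,4Z,7S,8R)-7-bromo-8-ethyl-3,6,7,8-tetrahydro-2H-oxocin-2-yl]-5-hydroxypent-2-enal | O=C/C=C/C[C@@H](O)[C@H]1C/C=C\C[C@H](Br)[C@@H](CC)O1 | intermediate
18 | deacetyllaurencin | C#C/C=C/C[C@@H](O)[C@H]1C/C=C\C[C@H](Br)[C@@H](CC)O1 | intermediate
19 | (+)-laurencin | C#C/C=C/C[C@@H](OC(C)=O)[C@H]1C/C=C\C[C@H](Br)[C@@H](CC)O1 | target

## Step count and risks
Total step count: 9. Longest linear sequence: 9 (fully linear from 1 and 2).

**Step 4 (the proposed new step).**
- The free carbene may cyclopropanate the vinyl group or the product alkene.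
- It may attack the C–Br bond.
- The ylide may undergo a [1,2] shift or a beta-elimination.
- Some E-oxocene or some C7 epimer may form.

The fallback sets out from 8 (with 9) and comes back at 12. It gives up light and the free carbene. Compound 9 is added slowly to 8 and 2–5 mol % copper bis(hexafluoroacetylacetonate), Cu(CF3COCHCOCF3)2, in refluxing CH2Cl2. This is the established copper-carbenoid route to allylic oxonium ylides and their [2,3] rearrangement, and it has intermolecular precedent. The electrophilic metal-bound carbene prefers the ether oxygen over the alkene and the bromide. The ylide stays metal-associated, and chemoselectivity can be tuned through the ligand. Compounds outside the list on this path: none F0.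

**Step 3.** The facial selectivity of the bromonium cyclisation rests on analogy with iodocyclisations and may be modest. The fallback sets out from 7 and comes back at 7. It does not try to raise the selectivity and turns the step into a separate-and-recycle loop. The mixture from 7 is chromatographed and 8 goes forward. The unwanted isomer (2S,3R,5S)-3-bromo-2-ethyl-5-vinyloxolane F1 is treated with Zn dust in EtOH at rt, then water. This Boord-type reductive beta-elimination of the beta-bromo ether regenerates 7 with C10 intact. The E geometry is favoured and is checked before re-use.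

**Step 6.** The hindered ring oxygen, which sits between two secondary carbons, may chelate poorly, so the C6 selectivity could be low or Felkin-type. The fallback sets out from 13 and comes back at 15. C6 is then set by reduction instead of by C–C bond formation.
- CH2=CHCH2MgBr in THF at −78 °C gives 15 together with (1S)-1-[(2R,4Z,7S,8R)-7-bromo-8-ethyl-3,6,7,8-tetrahydro-2H-oxocin-2-yl]but-3-en-1-ol F2.
- Dess–Martin oxidation of the mixture gives 1-[(2R,4Z,7S,8R)-7-bromo-8-ethyl-3,6,7,8-tetrahydro-2H-oxocin-2-yl]but-3-en-1-one F3.
- LiBH(s-Bu)3 in THF at −78 °C reduces F3 under Felkin–Anh control, with hydride anti to the C7–O bond, to the (6R,7R) alcohol 15.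

Further compounds
F0 | step 4 | none | none
F1 | step 3 | (2S,3R,5S)-3-bromo-2-ethyl-5-vinyloxolane | C=C[C@@H]1C[C@@H](Br)[C@H](CC)O1
F2 | step 6 | (1S)-1-[(2R,4Z,7S,8R)-7-bromo-8-ethyl-3,6,7,8-tetrahydro-2H-oxocin-2-yl]but-3-en-1-ol | C=CC[C@H](O)[C@H]1C/C=C\C[C@H](Br)[C@@H](CC)O1
F3 | step 6 | 1-[(2R,4Z,7S,8R)-7-bromo-8-ethyl-3,6,7,8-tetrahydro-2H-oxocin-2-yl]but-3-en-1-one | C=CCC(=O)[C@H]1C/C=C\C[C@H](Br)[C@@H](CC)O1
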